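**Retrosynthetic overview**
1. The acetate comes off last; the 1,2-dioxane is cut into a C11 allylic chloride and a C7,C8-epoxide (H2O2 opens the epoxide at tertiary C8, then the hydroperoxide closes onto C11).
2. The 14-membered carbocycle is opened at C11–C12: Nozaki–Hiyama–Kishi closure of a (Z)-alkenyl iodide onto an aldehyde.
3. The trans α-methylene lactone (C1–C2 bond) is cut into two fragments of similar size: epoxy-enal 12 (C2–C11) and allylboronate 20 (C12–C17, C1, C20), joined by allylboration/lactonization.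
4. 12 comes from a B-alkyl Suzuki coupling (C6–C7) and a Shi epoxidation; 20 comes from but-2-yn-1-ol, methyl propiolate and ICH2Bpin.
5. Ring order: oxirane, then γ-lactone, then 14-membered ring, then 1,2-dioxane.

Locants: cembrane numbering (C1 carries acrylate carbon C15; C2 is the lactone carbinol; C16 is the lactone carbonyl; C17 the exocyclic methylene; methyls C18, C19, C20 sit on C4, C8, C12). Target = (1S,2R,3E,7S,8R,11S,12Z)-7-acetoxy-8,11-epidioxycembra-3,12,15(17)-trien-16,2-olide.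
The catalysts in steps 13 and 15 are defined as the antipodes that give the 1S,2R and 11S configurations.

**Route**

Step 1
Reactants: 1 pent-4-yn-1-ol
Product: 3 (4E)-5-iodo-4-methylpent-4-en-1-ol, via alkenylalane 2 (not isolated)
Conditions: AlMe3 (3 equiv), Cp2ZrCl2 (0.25 equiv), CH2Cl2, 0 °C to rt; then I2, THF, −30 °C
Reagents that add atoms: trimethylaluminium C[Al](C)C; iodine II
Why: Negishi zirconium-catalysed carboalumination adds Me and Al syn across the terminal alkyne (Me to the internal carbon), and iodinolysis with retention gives the (E)-iodide that fixes the C7=C8 geometry.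

Step 2
Reactants: 3 (4E)-5-iodo-4-methylpent-4-en-1-ol
Product: 4 tert-butyl{[(4E)-5-iodo-4-methylpent-4-en-1-yl]oxy}dimethylsilane
Conditions: TBSCl, imidazole, CH2Cl2, rt
Reagents that add atoms: tert-butyldimethylsilyl chloride CC(C)(C)[Si](C)(C)Cl
Why: Standard silylation of the primary alcohol, which must stay masked so that it cannot attack the later 7,8-epoxide.

Step 3
Reactants: 5 (2E)-3-methylpent-2-en-4-yn-1-ol
Product: 6 (2E)-3-methylpent-2-en-4-yn-1-yl 2,2-dimethylpropanoate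
Conditions: PivCl, pyridine, DMAP (cat.), CH2Cl2, 0 °C to rt
Reagents that add atoms: pivaloyl chloride CC(C)(C)C(Cl)=O
Why: Acylation gives a base-stable allylic ester whose electron withdrawal later deactivates the C3=C4 alkene towards epoxidation.

Step 4
Reactants: 6 (2E)-3-methylpent-2-en-4-yn-1-yl 2,2-dimethylpropanoate
Product: 7 (2E)-3-methylpenta-2,4-dien-1-yl 2,2-dimethylpropanoate
Conditions: H2 (1 atm), Pd/CaCO3 poisoned with Pb(OAc)2 (Lindlar catalyst), quinoline, EtOAc, rt, stopped at 1 equiv H2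
Reagents that add atoms: none
Why: Lindlar semihydrogenation reduces the terminal alkyne to a vinyl group and leaves the trisubstituted (E)-alkene untouched.

Step 5
Reactants: 7 (2E)-3-methylpenta-2,4-dien-1-yl 2,2-dimethylpropanoate; 4 tert-butyl{[(4E)-5-iodo-4-methylpent-4-en-1-yl]oxy}dimethylsilane
Product: 9 (2E,6E)-10-[(tert-butyldimethylsilyl)oxy]-3,7-dimethyldeca-2,6-dien-1-yl 2,2-dimethylpropanoate, via alkylborane 8 (not isolated)
Conditions: 9-BBN-H, THF, 0 °C to rt; then 4, PdCl2(dppf) (5 mol%), AsPh3, Cs2CO3, DMF/THF/H2O, rt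
Reagents that add atoms: none
Why: 9-BBN hydroborates only the monosubstituted terminus of the diene (anti-Markovnikov), and the B-alkyl Suzuki–Miyaura coupling forms C6–C7 with retention of both alkene geometries.

Step 6
Reactants: 9 (2E,6E)-10-[(tert-butyldimethylsilyl)oxy]-3,7-dimethyldeca-2,6-dien-1-yl 2,2-dimethylpropanoate
Product: 10 (2E)-5-[(2S,3S)-3-{3-[(tert-butyldimethylsilyl)oxy]propyl}-3-methyloxiran-2-yl]-3-methylpent-2-en-1-yl 2,2-dimethylpropanoate
Conditions: L-fructose-derived Shi ketone (1,2:4,5-di-O-isopropylidene-β-L-erythro-2,3-hexodiulo-2,6-pyranose, 30 mol%), KHSO5 (as 2KHSO5·KHSO4·K2SO4), K2CO3, Bu4NHSO4, Na2B4O7 buffer, MeCN/dimethoxymethane/H2O, 0 °C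
Reagents that add atoms: potassium peroxymonosulfate [K+].OOS([O-])(=O)=O
Why: Shi asymmetric epoxidation attacks only the electron-rich distal trisubstituted alkene (the allylic-ester alkene is deactivated), and the spiro transition state of the L-series ketone delivers oxygen to the face that gives the (7S,8S)-epoxide.

Step 7
Reactants: 10 (2E)-5-[(2S,3S)-3-{3-[(tert-butyldimethylsilyl)oxy]propyl}-3-methyloxiran-2-yl]-3-methylpent-2-en-1-yl 2,2-dimethylpropanoate
Product: 11 (2E)-5-[(2S,3S)-3-{3-[(tert-butyldimethylsilyl)oxy]propyl}-3-methyloxiran-2-yl]-3-methylpent-2-en-1-ol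
Conditions: i-Bu2AlH (2.2 equiv), CH2Cl2, −78 °C; aqueous KNaC4H4O6 work-up
Reagents that add atoms: none
Why: Reductive ester cleavage with DIBAL at −78 °C frees the allylic alcohol without opening the trisubstituted epoxide or touching the silyl ether.

Step 8
Reactants: 11 (2E)-5-[(2S,3S)-3-{3-[(tert-butyldimethylsilyl)oxy]propyl}-3-methyloxiran-2-yl]-3-methylpent-2-en-1-ol
Product: 12 (2E)-5-[(2S,3S)-3-{3-[(tert-butyldimethylsilyl)oxy]propyl}-3-methyloxiran-2-yl]-3-methylpent-2-enal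
Conditions: MnO2 (20 equiv), CH2Cl2, rt
Reagents that add atoms: none
Why: Neutral allylic oxidation with MnO2 gives the (E)-enal without E/Z erosion or acid that could open the epoxide.

Step 9
Reactants: 13 but-2-yn-1-ol
Product: 15 (2Z)-3-iodobut-2-en-1-ol, via alkenylaluminate 14 (not isolated)
Conditions: NaAlH2(OCH2CH2OMe)2 (Red-Al), Et2O/THF, 0 °C to rt; then I2, THF, −78 °C
Reagents that add atoms: iodine II
Why: Alkoxide-directed trans-hydroalumination puts H on C2 and Al on C3 in a five-membered aluminate, and iodinolysis with retention gives the (Z)-iodide that becomes the C12=C13 geometry.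

Step 10
Reactants: 15 (2Z)-3-iodobut-2-en-1-ol
Product: 16 (2Z)-1-bromo-3-iodobut-2-ene
Conditions: CBr4, PPh3, CH2Cl2, 0 °C
Reagents that add atoms: carbon tetrabromide BrC(Br)(Br)Br
Why: Appel bromination of the primary allylic alcohol proceeds without allylic transposition or loss of alkene geometry.

Step 11
Reactants: 16 (2Z)-1-bromo-3-iodobut-2-ene; 17 methyl prop-2-ynoate
Product: 18 methyl (5Z)-6-iodohept-5-en-2-ynoate
Conditions: CuI, NaI, K2CO3, DMF, rt
Reagents that add atoms: none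
Why: Copper-mediated alkynylation (copper acetylide SN2 on the primary allylic bromide) gives the skipped enynoate under carbonate conditions too mild to isomerise it.

Step 12
Reactants: 18 methyl (5Z)-6-iodohept-5-en-2-ynoate
Product: 20 methyl (2Z,5Z)-6-iodo-2-[(4,4,5,5-tetramethyl-1,3,2-dioxaborolan-2-yl)methyl]hepta-2,5-dienoate, via alkenylalane 19 (not isolated)
Conditions: i-Bu2AlH, HMPA, MeCu (10 mol%, from MeLi and CuI), THF, −50 °C; then ICH2Bpin, −50 to 0 °C
Reagents that add atoms: 2-(iodomethyl)-4,4,5,5-tetramethyl-1,3,2-dioxaborolane CC1(C)OB(CI)OC1(C)C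
Why: Conjugate syn-hydroalumination of the ynoate followed by alkylation of the α-metallated acrylate with the iodomethylboronate places the CH2B group cis to the new β-hydrogen, so the C14 chain lies trans to CH2B (the (E)-crotyl-type allylboronate).

Step 13
Reactants: 12 (2E)-5-[(2S,3S)-3-{3-[(tert-butyldimethylsilyl)oxy]propyl}-3-methyloxiran-2-yl]-3-methylpent-2-enal; 20 methyl (2Z,5Z)-6-iodo-2-[(4,4,5,5-tetramethyl-1,3,2-dioxaborolan-2-yl)methyl]hepta-2,5-dienoate
Product: 22 (4S,5R)-5-{(1E)-4-[(2S,3S)-3-(3-hydroxypropyl)-3-methyloxiran-2-yl]-2-methylbut-1-en-1-yl}-4-[(2Z)-3-iodobut-2-en-1-yl]-3-methylideneoxolan-2-one, via boryl ether 21 (not isolated)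
Conditions: 3,3'-bis(2,4,6-triisopropylphenyl)-1,1'-binaphthalene-2,2'-diyl hydrogen phosphate (TRIP, 10 mol%, the enantiomer that furnishes the (4S,5R) lactone), 4 Å MS, toluene, 0 °C to rt; then Bu4NF/AcOH (1:1), THF, rt
Reagents that add atoms: none
Why: Allylboration through a closed chair transition state is stereospecific, so the boronate geometry gives the anti adduct and hence the trans lactone, while the chiral phosphoric acid selects the aldehyde face to set C1 (S) and C2 (R); fluoride then removes the boryl and silyl groups and the γ-hydroxy ester lactonizes.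

Step 14
Reactants: 22 (4S,5R)-5-{(1E)-4-[(2S,3S)-3-(3-hydroxypropyl)-3-methyloxiran-2-yl]-2-methylbut-1-en-1-yl}-4-[(2Z)-3-iodobut-2-en-1-yl]-3-methylideneoxolan-2-one
Product: 23 (4S,5R)-4-[(2Z)-3-iodobut-2-en-1-yl]-5-{(1E)-2-methyl-4-[(2S,3S)-3-methyl-3-(3-oxopropyl)oxiran-2-yl]but-1-en-1-yl}-3-methylideneoxolan-2-one
Conditions: SO3·pyridine, DMSO, i-Pr2NEt, CH2Cl2, 0 °C
Reagents that add atoms: none
Why: Parikh–Doering oxidation is basic throughout, so the 4,5-epoxy alcohol is converted to the aldehyde before acid-promoted tetrahydrofuran formation can occur.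

Step 15
Reactants: 23 (4S,5R)-4-[(2Z)-3-iodobut-2-en-1-yl]-5-{(1E)-2-methyl-4-[(2S,3S)-3-methyl-3-(3-oxopropyl)oxiran-2-yl]but-1-en-1-yl}-3-methylideneoxolan-2-one
Product: 24 (1S,2R,3E,7S,8S,11S,12Z)-7,8-epoxy-11-hydroxycembra-3,12,15(17)-trien-16,2-olide
Conditions: CrCl2 (8 equiv), N-{2-[4-(propan-2-yl)-4,5-dihydro-1,3-oxazol-2-yl]-6-methylphenyl}methanesulfonamide (9 equiv, the enantiomer that gives 11S), Et3N, NiCl2·(2,9-dimethyl-1,10-phenanthroline) (cat.), THF/MeCN, rt, slow addition to 2 mM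
Reagents that add atoms: none
Why: Nozaki–Hiyama–Kishi macrocyclization adds the alkenylchromium (formed with retention of the Z geometry) to the aldehyde to close the 14-membered ring at C11–C12, and the chiral sulfonamide ligand on chromium selects the aldehyde face to give the 11S carbinol.

Step 16
Reactants: 24 (1S,2R,3E,7S,8S,11S,12Z)-7,8-epoxy-11-hydroxycembra-3,12,15(17)-trien-16,2-olide
Product: 25 (1S,2R,3E,7S,8S,11R,12Z)-11-chloro-7,8-epoxycembra-3,12,15(17)-trien-16,2-olide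
Conditions: PPh3, hexachloroacetone, CH2Cl2, 0 °C, 20 min
Reagents that add atoms: hexachloroacetone ClC(Cl)(Cl)C(=O)C(Cl)(Cl)Cl
Why: The Magid variant of the Appel reaction converts secondary allylic alcohols to chlorides by SN2 with inversion (11S to 11R) and without allylic transposition, and it removes the hydroxyl that would otherwise attack the epoxide.

Step 17
Reactants: 25 (1S,2R,3E,7S,8S,11R,12Z)-11-chloro-7,8-epoxycembra-3,12,15(17)-trien-16,2-olide
Product: 27 (1S,2R,3E,7S,8R,11S,12Z)-8,11-epidioxy-7-hydroxycembra-3,12,15(17)-trien-16,2-olide, via hydroperoxide 26 (not isolated)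
Conditions: anhydrous H2O2 in Et2O (20 equiv), H3PMo12O40 (5 mol%), rt; aqueous wash, solvent exchange; then Cs2CO3, DMF, 0 °C
Reagents that add atoms: hydrogen peroxide OO
Why: Molybdenum-catalysed perhydrolysis opens the epoxide at tertiary C8 with inversion (8S to 8R, C7 unchanged), and the resulting peroxide anion closes the dioxane by 6-exo-tet SN2 on the allylic chloride with inversion (11R to 11S).

Step 18
Reactants: 27 (1S,2R,3E,7S,8R,11S,12Z)-8,11-epidioxy-7-hydroxycembra-3,12,15(17)-trien-16,2-olide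
Product: 28 (1S,2R,3E,7S,8R,11S,12Z)-7-acetoxy-8,11-epidioxycembra-3,12,15(17)-trien-16,2-olide
Conditions: Ac2O, pyridine, DMAP (cat.), CH2Cl2, 0 °C to rt
Reagents that add atoms: acetic anhydride CC(=O)OC(C)=O
Why: DMAP-catalysed acylation of the secondary C7 alcohol is mild enough for the dialkyl peroxide and the α-methylene lactone and gives the target.

**Compound list**
1 | pent-4-yn-1-ol | C#CCCCO | starting material
2 | dimethyl{(1E)-5-[(dimethylalumanyl)oxy]-2-methylpent-1-en-1-yl}alumane | C[Al](C)OCCC/C(C)=C/[Al](C)C | intermediate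
3 | (4E)-5-iodo-4-methylpent-4-en-1-ol | OCCC/C(C)=C/I | intermediate
4 | tert-butyl{[(4E)-5-iodo-4-methylpent-4-en-1-yl]oxy}dimethylsilane | CC(C)(C)[Si](C)(C)OCCC/C(C)=C/I | intermediate
5 | (2E)-3-methylpent-2-en-4-yn-1-ol | C#C/C(C)=C/CO | starting material
6 | (2E)-3-methylpent-2-en-4-yn-1-yl 2,2-dimethylpropanoate | C#C/C(C)=C/COC(=O)C(C)(C)C | intermediate
7 | (2E)-3-methylpenta-2,4-dien-1-yl 2,2-dimethylpropanoate | C=C/C(C)=C/COC(=O)C(C)(C)C | intermediate
8 | (2E)-5-(9-borabicyclo[3.3.1]nonan-9-yl)-3-methylpent-2-en-1-yl 2,2-dimethylpropanoate | CC(C)(C)C(=O)OC/C=C(\C)CCB1C2CCCC1CCC2 | intermediate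
9 | (2E,6E)-10-[(tert-butyldimethylsilyl)oxy]-3,7-dimethyldeca-2,6-dien-1-yl 2,2-dimethylpropanoate | CC(C)(C)C(=O)OC/C=C(\C)CC/C=C(\C)CCCO[Si](C)(C)C(C)(C)C | intermediate
10 | (2E)-5-[(2S,3S)-3-{3-[(tert-butyldimethylsilyl)oxy]propyl}-3-methyloxiran-2-yl]-3-methylpent-2-en-1-yl 2,2-dimethylpropanoate | CC(C)(C)C(=O)OC/C=C(\C)CC[C@@H]1O[C@@]1(C)CCCO[Si](C)(C)C(C)(C)C | intermediate
11 | (2E)-5-[(2S,3S)-3-{3-[(tert-butyldimethylsilyl)oxy]propyl}-3-methyloxiran-2-yl]-3-methylpent-2-en-1-ol | OC/C=C(\C)CC[C@@H]1O[C@@]1(C)CCCO[Si](C)(C)C(C)(C)C | intermediate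
12 | (2E)-5-[(2S,3S)-3-{3-[(tert-butyldimethylsilyl)oxy]propyl}-3-methyloxiran-2-yl]-3-methylpent-2-enal | O=C/C=C(\C)CC[C@@H]1O[C@@]1(C)CCCO[Si](C)(C)C(C)(C)C | intermediate
13 | but-2-yn-1-ol | CC#CCO | starting material
14 | sodium 2,2-bis(2-methoxyethoxy)-3-methyl-2,5-dihydro-1,2-oxaaluminol-2-uide | CC1=CCO[Al-]1(OCCOC)OCCOC.[Na+] | intermediate
15 | (2Z)-3-iodobut-2-en-1-ol | C/C(I)=C/CO | intermediate
16 | (2Z)-1-bromo-3-iodobut-2-ene | C/C(I)=C/CBr | intermediate
17 | methyl prop-2-ynoate | C#CC(=O)OC | starting material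
18 | methyl (5Z)-6-iodohept-5-en-2-ynoate | C/C(I)=C/CC#CC(=O)OC | intermediate
19 | methyl (2E,5Z)-2-[bis(2-methylpropyl)alumanyl]-6-iodohepta-2,5-dienoate | C/C(I)=C/C/C=C(/[Al](CC(C)C)CC(C)C)C(=O)OC | intermediate
20 | methyl (2Z,5Z)-6-iodo-2-[(4,4,5,5-tetramethyl-1,3,2-dioxaborolan-2-yl)methyl]hepta-2,5-dienoate | C/C(I)=C/C/C=C(/CB1OC(C)(C)C(C)(C)O1)C(=O)OC | intermediate
21 | methyl (3S,4R,5E)-8-[(2S,3S)-3-{3-[(tert-butyldimethylsilyl)oxy]propyl}-3-methyloxiran-2-yl]-3-[(2Z)-3-iodobut-2-en-1-yl]-6-methyl-2-methylidene-4-[(4,4,5,5-tetramethyl-1,3,2-dioxaborolan-2-yl)oxy]oct-5-enoate | COC(=O)C(=C)[C@H](C/C=C(/C)I)[C@H](OB1OC(C)(C)C(C)(C)O1)/C=C(\C)CC[C@@H]1O[C@@]1(C)CCCO[Si](C)(C)C(C)(C)C | intermediate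
22 | (4S,5R)-5-{(1E)-4-[(2S,3S)-3-(3-hydroxypropyl)-3-methyloxiran-2-yl]-2-methylbut-1-en-1-yl}-4-[(2Z)-3-iodobut-2-en-1-yl]-3-methylideneoxolan-2-one | C=C1C(=O)O[C@H](/C=C(\C)CC[C@@H]2O[C@@]2(C)CCCO)[C@H]1C/C=C(/C)I | intermediate
23 | (4S,5R)-4-[(2Z)-3-iodobut-2-en-1-yl]-5-{(1E)-2-methyl-4-[(2S,3S)-3-methyl-3-(3-oxopropyl)oxiran-2-yl]but-1-en-1-yl}-3-methylideneoxolan-2-one | C=C1C(=O)O[C@H](/C=C(\C)CC[C@@H]2O[C@@]2(C)CCC=O)[C@H]1C/C=C(/C)I | intermediate
24 | (1S,2R,3E,7S,8S,11S,12Z)-7,8-epoxy-11-hydroxycembra-3,12,15(17)-trien-16,2-olide | C=C1C(=O)O[C@@H]2/C=C(\C)CC[C@@H]3O[C@@]3(C)CC[C@H](O)/C(C)=C\C[C@@H]12 | intermediate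
25 | (1S,2R,3E,7S,8S,11R,12Z)-11-chloro-7,8-epoxycembra-3,12,15(17)-trien-16,2-olide | C=C1C(=O)O[C@@H]2/C=C(\C)CC[C@@H]3O[C@@]3(C)CC[C@@H](Cl)/C(C)=C\C[C@@H]12 | intermediate
26 | (1S,2R,3E,7S,8R,11R,12Z)-11-chloro-8-hydroperoxy-7-hydroxycembra-3,12,15(17)-trien-16,2-olide | C=C1C(=O)O[C@@H]2/C=C(\C)CC[C@H](O)[C@](C)(OO)CC[C@@H](Cl)/C(C)=C\C[C@@H]12 | intermediate
27 | (1S,2R,3E,7S,8R,11S,12Z)-8,11-epidioxy-7-hydroxycembra-3,12,15(17)-trien-16,2-olide | C=C1C(=O)O[C@@H]2/C=C(\C)CC[C@H](O)[C@@]3(C)CC[C@H](OO3)/C(C)=C\C[C@@H]12 | intermediate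
28 | (1S,2R,3E,7S,8R,11S,12Z)-7-acetoxy-8,11-epidioxycembra-3,12,15(17)-trien-16,2-olide (CNP0238885.5) | C=C1C(=O)O[C@@H]2/C=C(\C)CC[C@H](OC(C)=O)[C@@]3(C)CC[C@H](OO3)/C(C)=C\C[C@@H]12 | target

**Totals**
Total step count: 18.
Longest linear sequence: 12 steps (3, 4, 5, 6, 7, 8, 13, 14, 15, 16, 17, 18; the branch through steps 1 and 2 is equally long; the boronate branch 9–12 is shorter).

**Three steps most likely to fail**

Step 13 (catalyst control of C1/C2 with this ester-substituted boronate is an extrapolation, and the acid catalyst sits next to a trisubstituted epoxide). The fallback sets out from 16 and comes back at 22, and moves the source of asymmetry from the catalyst to a covalently bound auxiliary. 16 is coupled (CuI, NaI, K2CO3, DMF) with the propiolate ester of 8-phenylmenthol (the enantiomer that delivers 22) to give 5-methyl-2-(2-phenylpropan-2-yl)cyclohexyl (5Z)-6-iodohept-5-en-2-ynoate F1. This is taken through the conditions of step 12 to 5-methyl-2-(2-phenylpropan-2-yl)cyclohexyl (2Z,5Z)-6-iodo-2-[(4,4,5,5-tetramethyl-1,3,2-dioxaborolan-2-yl)methyl]hepta-2,5-dienoate F2. Uncatalysed thermal allylboration of 12 with F2 (toluene, 60 °C, no acid) is still stereospecific for the trans lactone; Bu4NF/AcOH then lactonizes with loss of the auxiliary and returns 22, the minor diastereomer being removed by chromatography.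

Step 15 (ring closure and ligand control of C11 in one event). The fallback sets out from 23 and comes back at 24, and sets C11 by ketone reduction instead of C–C bond formation. Ligand-free closure (CrCl2, NiCl2 cat., DMSO, 2 mM) gives 24 mixed with its epimer (1S,2R,3E,7S,8S,11R,12Z)-7,8-epoxy-11-hydroxycembra-3,12,15(17)-trien-16,2-olide F3. The mixture is oxidised (Dess–Martin periodinane, NaHCO3, CH2Cl2) to (1S,2R,3E,7S,8S,12Z)-7,8-epoxy-11-oxocembra-3,12,15(17)-trien-16,2-olide F4. Corey–Bakshi–Shibata reduction ((R)-2-methyl-CBS-oxazaborolidine, catecholborane, toluene, −78 °C; the alkenyl side acts as the large group) gives 24.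

Step 17 (the allylic chloride may ionise or the peroxide anion may attack the α-methylene lactone before it closes the ring). The fallback sets out from 25 and comes back at 27, and reverses the order of the two C–O bond formations. The chloride is displaced by the caesium salt of 2-hydroperoxy-2-methoxypropane (CsOH, DMF, 0 °C, SN2 with inversion) to give (1S,2R,3E,7S,8S,11S,12Z)-7,8-epoxy-11-[(2-methoxypropan-2-yl)peroxy]cembra-3,12,15(17)-trien-16,2-olide F5. Mild acid (H3PMo12O40 cat., wet Et2O) unmasks (1S,2R,3E,7S,8S,11S,12Z)-7,8-epoxy-11-hydroperoxycembra-3,12,15(17)-trien-16,2-olide F6, whose hydroperoxide opens the epoxide 6-exo at tertiary C8 with inversion to give 27.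

**Further compounds**
F1 | step 13 | 5-methyl-2-(2-phenylpropan-2-yl)cyclohexyl (5Z)-6-iodohept-5-en-2-ynoate (the structures of F1 and F2 do not show the hand of the 8-phenylmenthyl group) | CC1CCC(C(C1)OC(=O)C#CC/C=C(/C)I)C(C)(C)c1ccccc1
F2 | step 13 | 5-methyl-2-(2-phenylpropan-2-yl)cyclohexyl (2Z,5Z)-6-iodo-2-[(4,4,5,5-tetramethyl-1,3,2-dioxaborolan-2-yl)methyl]hepta-2,5-dienoate | CC1CCC(C(C1)OC(=O)/C(CB1OC(C)(C)C(C)(C)O1)=C\C/C=C(/C)I)C(C)(C)c1ccccc1
F3 | step 15 | (1S,2R,3E,7S,8S,11R,12Z)-7,8-epoxy-11-hydroxycembra-3,12,15(17)-trien-16,2-olide | C=C1C(=O)O[C@@H]2/C=C(\C)CC[C@@H]3O[C@@]3(C)CC[C@@H](O)/C(C)=C\C[C@@H]12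
F4 | step 15 | (1S,2R,3E,7S,8S,12Z)-7,8-epoxy-11-oxocembra-3,12,15(17)-trien-16,2-olide | C=C1C(=O)O[C@@H]2/C=C(\C)CC[C@@H]3O[C@@]3(C)CCC(=O)/C(C)=C\C[C@@H]12
F5 | step 17 | (1S,2R,3E,7S,8S,11S,12Z)-7,8-epoxy-11-[(2-methoxypropan-2-yl)peroxy]cembra-3,12,15(17)-trien-16,2-olide | C=C1C(=O)O[C@@H]2/C=C(\C)CC[C@@H]3O[C@@]3(C)CC[C@H](OOC(C)(C)OC)/C(C)=C\C[C@@H]12
F6 | step 17 | (1S,2R,3E,7S,8S,11S,12Z)-7,8-epoxy-11-hydroperoxycembra-3,12,15(17)-trien-16,2-olide | C=C1C(=O)O[C@@H]2/C=C(\C)CC[C@@H]3O[C@@]3(C)CC[C@H](OO)/C(C)=C\C[C@@H]12
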